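**Retrosynthetic overview**
1. C11–C12 and the free C13–OH/5-OH come from one final hydrogenation of an (E)-γ-aminoxy enone. The enone arises by Horner–Wadsworth–Emmons (HWE) olefination of a phthalide β-ketophosphonate with (S)-2-(anilinooxy)propanal, made in the flask by D-proline-catalysed α-aminoxylation of propanal (sets C13).
2. The β-ketophosphonate comes from a phthalide carboxylic acid by decarboxylative C-acylation of diethylphosphonoacetic acid.
3. The lactone ring (the only ring formed; the benzene ring is bought) and the C3 stereocenter come from a chiral Brønsted-acid-catalysed hydrolactonization of an ortho-(E)-alkenylbenzoic acid.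
4. That acid comes from Suzuki coupling of an aryl triflate with the (E)-alkenylboronate of methyl undec-10-ynoate, then saponification.
5. The aryl triflate comes from methyl 2,4,6-trihydroxybenzoate by 4-O-benzylation, mono-O-methylation and triflation.

Assumption: the sense of induction of the step 6 catalyst cannot be predicted with certainty; it is to be established on the first run, and whichever enantiomer gives the (S)-lactone is used.

**Step 1**
Reactants: 1 methyl 2,4,6-trihydroxybenzoate
Product: 2 methyl 4-(benzyloxy)-2,6-dihydroxybenzoate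
Conditions: BnBr (1.05 equiv), K2CO3 (1.1 equiv), acetone, rt
Reagents that add atoms: benzyl bromide, BrCc1ccccc1
Why: Williamson etherification; the 4-OH is the most acidic phenol (para to the ester) and the only one not hydrogen-bonded to the ester, so one equivalent of base and BnBr alkylates it preferentially.

**Step 2**
Reactants: 2 methyl 4-(benzyloxy)-2,6-dihydroxybenzoate
Product: 3 methyl 4-(benzyloxy)-2-hydroxy-6-methoxybenzoate
Conditions: MeI (1.1 equiv), K2CO3 (1.1 equiv), acetone, 40 °C
Reagents that add atoms: iodomethane, CI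
Why: Williamson O-methylation of one of two equivalent phenols; the remaining OH is then locked in a strong hydrogen bond to the ester carbonyl and resists a second methylation.

**Step 3**
Reactants: 3 methyl 4-(benzyloxy)-2-hydroxy-6-methoxybenzoate
Product: 4 methyl 4-(benzyloxy)-2-methoxy-6-[(trifluoromethanesulfonyl)oxy]benzoate
Conditions: Tf2O, pyridine, CH2Cl2, 0 °C
Reagents that add atoms: trifluoromethanesulfonic anhydride, O=S(=O)(OS(=O)(=O)C(F)(F)F)C(F)(F)F
Why: O-sulfonylation of the chelated phenol with the strongly electrophilic anhydride gives an aryl triflate for cross-coupling.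

**Step 4**
Reactants: 4 methyl 4-(benzyloxy)-2-methoxy-6-[(trifluoromethanesulfonyl)oxy]benzoate; 5 methyl undec-10-ynoate; 6 pinacolborane
Product: 8 methyl 4-(benzyloxy)-2-methoxy-6-[(1E)-11-methoxy-11-oxoundec-1-en-1-yl]benzoate, via alkenylboronate 7 (not isolated)
Conditions: 5, 6 (1.2 equiv), Cp2ZrHCl (5 mol %), Et3N (10 mol %), neat, 60 °C; then 4, PdCl2(dppf) (3 mol %), K3PO4 (3 equiv), THF–H2O, 65 °C
Reagents that add atoms: none
Why: Zirconocene-hydride-catalysed syn-hydroboration of the terminal alkyne gives the (E)-alkenylboronate regioselectively, and Suzuki–Miyaura coupling (oxidative addition of the triflate to zerovalent palladium) joins it to the arene with retention of the E geometry; both esters survive.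

**Step 5**
Reactants: 8 methyl 4-(benzyloxy)-2-methoxy-6-[(1E)-11-methoxy-11-oxoundec-1-en-1-yl]benzoate
Product: 9 (10E)-11-[5-(benzyloxy)-2-carboxy-3-methoxyphenyl]undec-10-enoic acid
Conditions: KOH (10 equiv), EtOH–H2O 4:1, 80 °C; then 1 M HCl, 0 °C
Reagents that add atoms: potassium hydroxide, [K+].[OH-]
Why: Saponification (BAc2) of both esters; the hindered di-ortho-substituted benzoate needs heat, while the benzyl ether and the alkene are inert to hydroxide.

**Step 6**
Reactants: 9 (10E)-11-[5-(benzyloxy)-2-carboxy-3-methoxyphenyl]undec-10-enoic acid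
Product: 10 10-[(1S)-6-(benzyloxy)-4-methoxy-3-oxo-1,3-dihydro-2-benzofuran-1-yl]decanoic acid
Conditions: IDPi (5 mol %, enantiomer giving the (S)-lactone), CHCl3, 40 °C
Reagents that add atoms: none
Why: Proposed new method: enantioselective Markovnikov hydrolactonization of a 1,2-disubstituted ortho-alkenylbenzoic acid by a confined, strongly acidic imidodiphosphorimidate (IDPi: two homochiral 3,3'-diaryl-BINOL units on a P–N–P core with N-triflyl groups) — the acid protonates the alkene carbon remote from the ring while its counter-anion stays hydrogen-bonded to the ortho-CO2H, so the incipient benzylic cation is captured 5-exo by the carboxyl oxygen inside the chiral pocket (concerted but asynchronous C–H/C–O bond formation), closing the lactone ring and setting C3 as (S) under catalyst control, the remote aliphatic CO2H being unable to compete (12-membered ring); the closest known reaction type is the IDPi-catalysed asymmetric intramolecular hydroalkoxylation and hydrolactonization of unactivated, mainly 1,1-disubstituted alkenes, together with the racemic strong-acid cyclization of 2-(alk-1-enyl)benzoic acids to 3-alkylphthalides.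

**Step 7**
Reactants: 10 10-[(1S)-6-(benzyloxy)-4-methoxy-3-oxo-1,3-dihydro-2-benzofuran-1-yl]decanoic acid
Product: 12 diethyl {11-[(1S)-6-(benzyloxy)-4-methoxy-3-oxo-1,3-dihydro-2-benzofuran-1-yl]-2-oxoundecyl}phosphonate, via acid chloride 11 (not isolated)
Conditions: (COCl)2, DMF (cat.), CH2Cl2, 0 °C to rt, evaporate; then (EtO)2P(O)CH2CO2H, MgCl2, Et3N, MeCN, 0 °C to rt; 1 M HCl
Reagents that add atoms: diethylphosphonoacetic acid, OC(=O)CP(=O)(OCC)OCC; oxalyl chloride, O=C(Cl)C(Cl)=O (chlorine of 11 only)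
Why: Masamune-type decarboxylative Claisen C-acylation of the magnesium enolate of diethylphosphonoacetic acid by the acid chloride gives the β-ketophosphonate under conditions (Et3N/MgCl2) too mild to open the lactone or epimerise C3.

**Step 8**
Reactants: 12 diethyl {11-[(1S)-6-(benzyloxy)-4-methoxy-3-oxo-1,3-dihydro-2-benzofuran-1-yl]-2-oxoundecyl}phosphonate; 13 propanal; 14 nitrosobenzene
Product: 16 (3S)-5-(benzyloxy)-7-methoxy-3-{(11E,13S)-10-oxo-13-[(phenylamino)oxy]tetradec-11-en-1-yl}-2-benzofuran-1(3H)-one, via aminoxy aldehyde 15 (not isolated)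
Conditions: 13 (1.8 equiv), 14 (1.5 equiv), D-proline (30 mol % vs 14), DMSO, rt, 30 min; excess 13 stripped under vacuum; then 12, LiCl, DBU, MeCN, 0 °C
Reagents that add atoms: none
Why: D-proline enamine catalysis (α-aminoxylation): the carboxylic acid of the enamine directs O-attack of PhN=O to one face, giving the (S)-α-aminoxy aldehyde (mirror image of the L-proline outcome), which is trapped at once by Masamune–Roush HWE olefination to the (E)-enone before it can racemise.

**Step 9**
Reactants: 16 (3S)-5-(benzyloxy)-7-methoxy-3-{(11E,13S)-10-oxo-13-[(phenylamino)oxy]tetradec-11-en-1-yl}-2-benzofuran-1(3H)-one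
Product: 17 (3S)-5-hydroxy-3-[(13S)-13-hydroxy-10-oxotetradecyl]-7-methoxy-2-benzofuran-1(3H)-one
Conditions: H2 (1 atm), 10 % Pd/C, EtOAc–EtOH, rt
Reagents that add atoms: none
Why: Heterogeneous hydrogenation/hydrogenolysis saturates the enone C=C, cleaves the N–O bond to free the C13 alcohol and removes the benzyl ether in one operation; neither stereocenter is touched, and the lactone C–O bond is poorly aligned with the arene for hydrogenolysis.

**Compound list**
1 | methyl 2,4,6-trihydroxybenzoate | COC(=O)c1c(O)cc(O)cc1O | starting material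
2 | methyl 4-(benzyloxy)-2,6-dihydroxybenzoate | COC(=O)c1c(O)cc(OCc2ccccc2)cc1O | intermediate
3 | methyl 4-(benzyloxy)-2-hydroxy-6-methoxybenzoate | COC(=O)c1c(O)cc(OCc2ccccc2)cc1OC | intermediate
4 | methyl 4-(benzyloxy)-2-methoxy-6-[(trifluoromethanesulfonyl)oxy]benzoate | COC(=O)c1c(OS(=O)(=O)C(F)(F)F)cc(OCc2ccccc2)cc1OC | intermediate
5 | methyl undec-10-ynoate | C#CCCCCCCCCC(=O)OC | starting material
6 | pinacolborane (4,4,5,5-tetramethyl-1,3,2-dioxaborolane) | [H]B1OC(C)(C)C(C)(C)O1 | starting material
7 | methyl (10E)-11-(4,4,5,5-tetramethyl-1,3,2-dioxaborolan-2-yl)undec-10-enoate | COC(=O)CCCCCCCC/C=C/B1OC(C)(C)C(C)(C)O1 | intermediate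
8 | methyl 4-(benzyloxy)-2-methoxy-6-[(1E)-11-methoxy-11-oxoundec-1-en-1-yl]benzoate | COC(=O)CCCCCCCC/C=C/c1cc(OCc2ccccc2)cc(OC)c1C(=O)OC | intermediate
9 | (10E)-11-[5-(benzyloxy)-2-carboxy-3-methoxyphenyl]undec-10-enoic acid | OC(=O)CCCCCCCC/C=C/c1cc(OCc2ccccc2)cc(OC)c1C(=O)O | intermediate
10 | 10-[(1S)-6-(benzyloxy)-4-methoxy-3-oxo-1,3-dihydro-2-benzofuran-1-yl]decanoic acid | COc1cc(OCc3ccccc3)cc2c1C(=O)O[C@H]2CCCCCCCCCC(=O)O | intermediate
11 | 10-[(1S)-6-(benzyloxy)-4-methoxy-3-oxo-1,3-dihydro-2-benzofuran-1-yl]decanoyl chloride | COc1cc(OCc3ccccc3)cc2c1C(=O)O[C@H]2CCCCCCCCCC(=O)Cl | intermediate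
12 | diethyl {11-[(1S)-6-(benzyloxy)-4-methoxy-3-oxo-1,3-dihydro-2-benzofuran-1-yl]-2-oxoundecyl}phosphonate | COc1cc(OCc3ccccc3)cc2c1C(=O)O[C@H]2CCCCCCCCCC(=O)CP(=O)(OCC)OCC | intermediate
13 | propanal | CCC=O | starting material
14 | nitrosobenzene | O=Nc1ccccc1 | starting material
15 | (2S)-2-[(phenylamino)oxy]propanal | C[C@H](ONc1ccccc1)C=O | intermediate
16 | (3S)-5-(benzyloxy)-7-methoxy-3-{(11E,13S)-10-oxo-13-[(phenylamino)oxy]tetradec-11-en-1-yl}-2-benzofuran-1(3H)-one | COc1cc(OCc3ccccc3)cc2c1C(=O)O[C@H]2CCCCCCCCCC(=O)/C=C/[C@H](C)ONc4ccccc4 | intermediate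
17 | (3S)-5-hydroxy-3-[(13S)-13-hydroxy-10-oxotetradecyl]-7-methoxy-2-benzofuran-1(3H)-one | COc1cc(O)cc2c1C(=O)O[C@H]2CCCCCCCCCC(=O)CC[C@H](C)O | target

**Step count and risks**
Total step count: 9. Longest linear sequence: 9 (1 to 17; compounds 5, 6, 13 and 14 are bought and enter directly).

Most likely to fail, step 6: the new hydrolactonization may be slow (the benzylic cation carries an ortho-carboxyl and two meta-alkoxy groups) or poorly enantioselective. The fallback uses known chemistry, sets out from 4 and comes back at 10. Sonogashira coupling of 4 with 5 (PdCl2(PPh3)2, CuI, Et3N, DMF, 60 °C) gives methyl 4-(benzyloxy)-2-methoxy-6-(11-methoxy-11-oxoundec-1-yn-1-yl)benzoate F1. Saponification (KOH, EtOH–H2O, then HCl) gives 11-[5-(benzyloxy)-2-carboxy-3-methoxyphenyl]undec-10-ynoic acid F2. DBU (cat.) in MeCN at 80 °C closes the ring by 5-exo-dig anti-addition of the carboxylate to give (Z)-10-[6-(benzyloxy)-4-methoxy-3-oxo-2-benzofuran-1(3H)-ylidene]decanoic acid F3. Asymmetric hydrogenation of its enol-lactone C=C with a cationic chiral phosphine–oxazoline complex of monovalent iridium, [Ir(cod)(SpinPHOX)]BArF, under H2 (30 bar) in CH2Cl2, with the ligand enantiomer chosen for the (S)-product, is established for 3-alkylidenephthalides and delivers 10.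

Second, step 8: the α-aminoxy aldehyde 15 is configurationally fragile and residual propanal or nitrosobenzene can consume the phosphonate. The fallback sets out from 11 (made from 10 as in step 7) and comes back at 17. Reduction of 11 with LiAlH(O-t-Bu)3 (THF, −78 °C) gives 10-[(1S)-6-(benzyloxy)-4-methoxy-3-oxo-1,3-dihydro-2-benzofuran-1-yl]decanal F4. Stetter addition to but-3-en-2-one (3-benzyl-5-(2-hydroxyethyl)-4-methylthiazolium chloride, Et3N, EtOH, 70 °C) gives the 1,4-diketone (3S)-5-(benzyloxy)-3-(10,13-dioxotetradecyl)-7-methoxy-2-benzofuran-1(3H)-one F5. A Prelog-selective alcohol dehydrogenase (cofactor recycled with propan-2-ol, buffer–DMSO, 30 °C) reduces only the methyl ketone, since the internal ketone is flanked by two long chains, and gives (3S)-5-(benzyloxy)-3-[(13S)-13-hydroxy-10-oxotetradecyl]-7-methoxy-2-benzofuran-1(3H)-one F6. Hydrogenolysis of the benzyl ether (H2, Pd/C, EtOAc) then gives 17.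

Third, step 1: mono-benzylation of a triphenol can give 2-O- and 2,4-di-O-benzyl products. The fallback sets out from 1 and comes back at 3, so it bypasses step 2 as well. Benzylation of the two most reactive phenols (BnBr 2.2 equiv, K2CO3, DMF, rt) gives methyl 2,4-bis(benzyloxy)-6-hydroxybenzoate F7, the last, carbonyl-chelated OH staying free. Forced methylation (MeI, K2CO3, DMF, 60 °C) gives methyl 2,4-bis(benzyloxy)-6-methoxybenzoate F8. Chelation-controlled removal of only the ortho-benzyl group with MgBr2·OEt2 (toluene–Et2O, 80 °C) gives 3.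

**Further compounds**
F1 | step 6 | methyl 4-(benzyloxy)-2-methoxy-6-(11-methoxy-11-oxoundec-1-yn-1-yl)benzoate | COC(=O)CCCCCCCCC#Cc1cc(OCc2ccccc2)cc(OC)c1C(=O)OC
F2 | step 6 | 11-[5-(benzyloxy)-2-carboxy-3-methoxyphenyl]undec-10-ynoic acid | OC(=O)CCCCCCCCC#Cc1cc(OCc2ccccc2)cc(OC)c1C(=O)O
F3 | step 6 | (Z)-10-[6-(benzyloxy)-4-methoxy-3-oxo-2-benzofuran-1(3H)-ylidene]decanoic acid | OC(=O)CCCCCCCC/C=C1\OC(=O)c2c(OC)cc(OCc3ccccc3)cc21
F4 | step 8 | 10-[(1S)-6-(benzyloxy)-4-methoxy-3-oxo-1,3-dihydro-2-benzofuran-1-yl]decanal | COc1cc(OCc3ccccc3)cc2c1C(=O)O[C@H]2CCCCCCCCCC=O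
F5 | step 8 | (3S)-5-(benzyloxy)-3-(10,13-dioxotetradecyl)-7-methoxy-2-benzofuran-1(3H)-one | COc1cc(OCc3ccccc3)cc2c1C(=O)O[C@H]2CCCCCCCCCC(=O)CCC(C)=O
F6 | step 8 | (3S)-5-(benzyloxy)-3-[(13S)-13-hydroxy-10-oxotetradecyl]-7-methoxy-2-benzofuran-1(3H)-one | COc1cc(OCc3ccccc3)cc2c1C(=O)O[C@H]2CCCCCCCCCC(=O)CC[C@H](C)O
F7 | step 1 | methyl 2,4-bis(benzyloxy)-6-hydroxybenzoate | COC(=O)c1c(O)cc(OCc2ccccc2)cc1OCc1ccccc1
F8 | step 1 | methyl 2,4-bis(benzyloxy)-6-methoxybenzoate | COC(=O)c1c(OC)cc(OCc2ccccc2)cc1OCc1ccccc1
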